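(The runs were generated by integration on assumed constants.)

Start from the midnight run: with 30 mM of L, its dose of E left 74.5% of the L, and the readings stopped moving. The autumn flask, with 15 mM, stopped too, showing 65.2% of L and 21.6% of D at 600 min. L still stands there, so read E as the limiting reagent, expect D at 10 h near that reading, and expect gamma, delta and theta to give little.

| flask | L | E | temperature | remark | time |
|---|---|---|---|---|---|
| autumn | 15 mM | 30 mM | 35 °C | the very flask that is asked about, followed so far |  |
| midnight | 30 mM | 30 mM | 30 °C | run made earlier |  |
| flask | 15 mM | 30.0 mM | 35 °C |  | 10 h |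

| run | time / min | D / % | L / % |
|---|---|---|---|
| autumn | 50.0 | 21.0 | 65.2 |
| autumn | 120 | 21.6 | 64.9 |
| autumn | 240 | 21.8 | 65.2 |
| autumn | 600 | 21.6 | 65.2 |
| midnight | 5.00 | 5.5 | 82.2 |
| midnight | 10.0 | 10.7 | 75.9 |
| midnight | 15.0 | 13.5 | 75.0 |
| midnight | 20.0 | 13.6 | 74.5 |

(each reading ± 0.5 percentage points)

1. D, in percent of the L first charged, at 10 h
2. the option that brings most further D ("none" if no option brings more than 2 percentage points) (delta / eta / gamma / theta / none)
3. D present, with what was taken out counted in, in percent of the L first charged, after eta
4. D present, with what was taken out counted in, in percent of the L first charged, after gamma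

- delta: at 10 h take out 90% of the D then present, then wait 20 h
- eta: at 10 h add E, 100% of the amount charged, then wait 20 h
- gamma: change nothing and wait 20 h more
- theta: at 10 h raise the temperature by 25 K, then wait 20 h

Autumn reads 0.428 and midnight 0.294 on the measure to carry, a dose's reach: the natural log of L charged over L left, which equals the rate constant of L + E going to G times the mean [E] over the run times the time.

Now solve two extreme flasks for eta, letting D follow L lost in the same share. Suppose X takes E and L a negligible part of it: reach ignores [L], the second dose repeats the reach, and D ends at 35.7%. Suppose E goes wholly to L: each dose takes the same millimoles per litre, and D ends at 43.2%.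

The runs point between the two, with one caution: midnight also ran cooler, at 30 °C. Reach in autumn stands above reach in midnight. L consumed reads 5.22 mM in autumn and 7.65 mM in midnight, a factor of 1.47 for twice the L. That factor sits midway between the extremes, so take their mean, 39.4%, as my estimate. L and D together fall short of the charge by 13.2%; any of that held as G can still become D, so my range runs up to 52.6%.

The forecast gives 21.6% now, eta as best, 44% after eta and 21.7% after gamma, on the ground that “Fresh E restarts the chemistry”. Its eta figure lies above my estimate and inside my range.

The flask gives 21.8% now and eta as best, with 44.8% after eta and 21.8% after gamma. Eta adds 23 percentage points; delta adds 0 points, gamma 0 points, theta 0 points.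

    J → D (k = 0.0126 s⁻¹, Ea = 94.0 kJ mol⁻¹)
    E + G ⇌ Q (K = 50.0 L mol⁻¹, k = 0.137 L mol⁻¹ s⁻¹, Ea = 56.0 kJ mol⁻¹, ΔH = −20.0 kJ mol⁻¹)
    2 E → X (k = 0.174 L mol⁻¹ s⁻¹, Ea = 43.0 kJ mol⁻¹)
    L + E → G (k = 0.0742 L mol⁻¹ s⁻¹, Ea = 43.0 kJ mol⁻¹)
    E + G → J (k = 0.548 L mol⁻¹ s⁻¹, Ea = 40.0 kJ mol⁻¹)
    Q → Z (k = 0.0905 s⁻¹, Ea = 89.0 kJ mol⁻¹)
    (constants at 35 °C)

At 10 h this flask holds E at 0% beside G at 7.73%, and eta's result stands 1.6 points above my second extreme and below the end of my range. Take the reach to the neighbour flask with 3.8 mM of L. It ends with 47.9% of L, a reach of 0.736, above autumn's 0.428. Autumn's reach asks it to consume 1.32 mM of L; autumn's amount asks for 5.22 mM, beyond its charge. It consumed 1.98 mM, between the two, and its D stands at 37.2%.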